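**Plan**
1. Retrosynthesis: the angelate C–O bond and the silyl and MOM ethers are cut first. One (2+2+1) cut then removes three bonds of the α-methylene-γ-butyrolactone and cyclopentane: O–C(=O), C(=O)–C(=CH2), and the ring-fusion C–C bond between the O–CH and the CH that carries C(=CH2).
2. Enabling feature: these two ring-fusion CH groups are adjacent cyclopentane atoms, each joined to the spiro quaternary carbon through one CH2. The cyclopentane plus lactone is therefore the carbonylative adduct of a CH2CHO arm and a CH2CH=C=CH2 arm on that carbon.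
3. The two arms go back to allyl and silylpropargyl groups on C6 of (S)-5-methylcyclohex-2-enone. Addition of a CH2OMOM anion with oxidative 1,3-transposition, α'-hydroxylation and 1,2-reduction complete the cyclohexene.
4. Forward order: cyclohexenone ring (step 1), quaternary carbon (2–3), cyclohexene functionality (4–8), arm adjustment (9–11), cyclopentane and lactone closed together as the last ring-forming event (12), ester and deprotection (13–15).
5. Stereochemistry: the C–CH3 centre comes from a catalyst-controlled Michael addition. The quaternary carbon and both carbinol centres follow from it by 1,2-induction and axial hydride delivery. The two ring-fusion centres arise in step 12, cis by ring constraint, with the face set by the spiro substituents.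

Key step: step 12

Remark: 3, 4 and 10 are epimer mixtures at one centre that is removed in the same or the next step, so their SMILES leave that centre open.

**Step 1**
Reactants: 1 (E)-but-2-enal; 2 tert-butyl 3-oxobutanoate
Product: 5 (5S)-5-methylcyclohex-2-en-1-one, via Michael adduct 3 (not isolated), via keto ester 4 (not isolated)
Conditions: (R)-2-{bis[3,5-bis(trifluoromethyl)phenyl][(trimethylsilyl)oxy]methyl}pyrrolidine (10 mol%), neat, rt; then p-toluenesulfonic acid monohydrate (20 mol%), toluene, 80 °C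
Reagents that add atoms: none
Why: Iminium-ion-catalysed Michael addition of the β-keto ester to the enal (organocatalytic Michael/aldol-condensation/decarboxylation cascade): the bulky diaryl(silyloxy)methyl group of the (R)-catalyst shields one face of the (E)-iminium ion so that the nucleophile should add to the Si face of C3 and set the (S)-methyl centre, after which acid closes the ring by intramolecular aldol condensation and removes the tert-butyl ester as isobutene and CO2.

**Step 2**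
Reactants: 5 (5S)-5-methylcyclohex-2-en-1-one
Product: 7 (5S,6R)-5-methyl-6-[3-(trimethylsilyl)prop-2-yn-1-yl]cyclohex-2-en-1-one, via lithium dienolate 6 (not isolated)
Conditions: LiN(iPr)2, THF, −78 °C; then 3-bromo-1-(trimethylsilyl)prop-1-yne, DMPU, −78 → −20 °C
Reagents that add atoms: 3-bromo-1-(trimethylsilyl)prop-1-yne, C[Si](C)(C)C#CCBr
Why: Kinetic α'-deprotonation gives the cross-conjugated dienolate, which the reactive propargylic bromide should alkylate anti to the adjacent methyl group (enolate alkylation); the new centre is planarised again in step 3.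

**Step 3**
Reactants: 7 (5S,6R)-5-methyl-6-[3-(trimethylsilyl)prop-2-yn-1-yl]cyclohex-2-en-1-one
Product: 9 (5S,6S)-5-methyl-6-(prop-2-en-1-yl)-6-[3-(trimethylsilyl)prop-2-yn-1-yl]cyclohex-2-en-1-one, via lithium dienolate 8 (not isolated)
Conditions: LiN(iPr)2, THF, −78 → 0 °C; then allyl bromide, DMPU, −78 → 0 °C
Reagents that add atoms: allyl bromide, C=CCBr
Why: Alkylation of the tetrasubstituted cross-conjugated enolate: allylic 1,2-strain with the enolate substituent forces the C5 methyl pseudoaxial, so allyl bromide should enter on the opposite face and form the quaternary carbon with allyl trans and the silylpropargyl group cis to the methyl (1,2-induction, as in sequential α'-dialkylations of 5-substituted cyclohexenones).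

**Step 4**
Reactants: 9 (5S,6S)-5-methyl-6-(prop-2-en-1-yl)-6-[3-(trimethylsilyl)prop-2-yn-1-yl]cyclohex-2-en-1-one
Product: 10 (5S,6S)-1-[(methoxymethoxy)methyl]-5-methyl-6-(prop-2-en-1-yl)-6-[3-(trimethylsilyl)prop-2-yn-1-yl]cyclohex-2-en-1-ol
Conditions: Bu3SnCH2OCH2OMe, n-BuLi, THF, −78 °C; then 9, −78 °C; then H2O
Reagents that add atoms: tributyl[(methoxymethoxy)methyl]stannane, CCCC[Sn](CCCC)(CCCC)COCOC
Why: Tin–lithium exchange gives the α-alkoxymethyllithium, a hard nucleophile that should add 1,2 to the non-enolisable enone carbonyl (organolithium 1,2-addition); the carbinol configuration is irrelevant because this carbon becomes sp2 in step 5.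

**Step 5**
Reactants: 10 (5S,6S)-1-[(methoxymethoxy)methyl]-5-methyl-6-(prop-2-en-1-yl)-6-[3-(trimethylsilyl)prop-2-yn-1-yl]cyclohex-2-en-1-ol
Product: 11 (4S,5S)-3-[(methoxymethoxy)methyl]-5-methyl-4-(prop-2-en-1-yl)-4-[3-(trimethylsilyl)prop-2-yn-1-yl]cyclohex-2-en-1-one
Conditions: pyridinium chlorochromate (C5H5NH)[CrO3Cl], 4 Å molecular sieves, CH2Cl2, rt
Reagents that add atoms: pyridinium chlorochromate, c1cc[nH+]cc1.[O-][Cr](=O)(=O)Cl (an oxo ligand becomes the ketone oxygen)
Why: Oxidative 1,3-transposition of the tertiary allylic alcohol (Babler–Dauben oxidation): the chromate ester undergoes a [3,3] shift to the secondary allylic chromate, which is oxidised to the β-substituted enone, so the oxygen moves to the future allylic carbinol carbon and the CH2OMOM branch ends up on the alkene.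

**Step 6**
Reactants: 11 (4S,5S)-3-[(methoxymethoxy)methyl]-5-methyl-4-(prop-2-en-1-yl)-4-[3-(trimethylsilyl)prop-2-yn-1-yl]cyclohex-2-en-1-one
Product: 13 (4S,5R,6S)-6-hydroxy-3-[(methoxymethoxy)methyl]-5-methyl-4-(prop-2-en-1-yl)-4-[3-(trimethylsilyl)prop-2-yn-1-yl]cyclohex-2-en-1-one, via potassium dienolate 12 (not isolated)
Conditions: KN(SiMe3)2, THF, −78 °C; then 3-phenyl-2-(phenylsulfonyl)oxaziridine, −78 °C; then AcOH
Reagents that add atoms: 3-phenyl-2-(phenylsulfonyl)oxaziridine, O=S(=O)(N1OC1c1ccccc1)c1ccccc1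
Why: Kinetic deprotonation at the α'-CH2 and electrophilic hydroxylation of the dienolate by the N-sulfonyloxaziridine (enolate oxidation) should occur anti to the adjacent methyl group and to the pseudoaxial propargyl arm, giving the hydroxyl trans to methyl.

**Step 7**
Reactants: 13 (4S,5R,6S)-6-hydroxy-3-[(methoxymethoxy)methyl]-5-methyl-4-(prop-2-en-1-yl)-4-[3-(trimethylsilyl)prop-2-yn-1-yl]cyclohex-2-en-1-one
Product: 14 (1S,2S,5S,6R)-4-[(methoxymethoxy)methyl]-6-methyl-5-(prop-2-en-1-yl)-5-[3-(trimethylsilyl)prop-2-yn-1-yl]cyclohex-3-ene-1,2-diol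
Conditions: NaBH4, CeCl3·7H2O, MeOH, −78 °C
Reagents that add atoms: none
Why: Luche 1,2-reduction: axial hydride delivery to the half-chair with pseudoequatorial hydroxyl and methyl should give the pseudoequatorial allylic alcohol, that is the trans-diol.

**Step 8**
Reactants: 14 (1S,2S,5S,6R)-4-[(methoxymethoxy)methyl]-6-methyl-5-(prop-2-en-1-yl)-5-[3-(trimethylsilyl)prop-2-yn-1-yl]cyclohex-3-ene-1,2-diol
Product: 15 (3S,4S,5R,6S)-3,4-bis[(tert-butyldimethylsilyl)oxy]-1-[(methoxymethoxy)methyl]-5-methyl-6-(prop-2-en-1-yl)-6-[3-(trimethylsilyl)prop-2-yn-1-yl]cyclohex-1-ene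
Conditions: TBSOTf, 2,6-lutidine, CH2Cl2, −78 → 0 °C
Reagents that add atoms: tert-butyldimethylsilyl trifluoromethanesulfonate, CC(C)(C)[Si](C)(C)OS(=O)(=O)C(F)(F)F
Why: Silylation of both secondary alcohols by the reactive silyl triflate protects the diol against the later oxidations and the carbonylation, and the MOM ether should survive under the hindered base at low temperature.

**Step 9**
Reactants: 15 (3S,4S,5R,6S)-3,4-bis[(tert-butyldimethylsilyl)oxy]-1-[(methoxymethoxy)methyl]-5-methyl-6-(prop-2-en-1-yl)-6-[3-(trimethylsilyl)prop-2-yn-1-yl]cyclohex-1-ene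
Product: 18 2-{(1R,4S,5S,6R)-4,5-bis[(tert-butyldimethylsilyl)oxy]-2-[(methoxymethoxy)methyl]-6-methyl-1-(prop-2-yn-1-yl)cyclohex-2-en-1-yl}ethan-1-ol, via silylalkynyl aldehyde 16 (not isolated), via silylalkynyl alcohol 17 (not isolated)
Conditions: OsO4 (2 mol%), NaIO4, 2,6-lutidine, dioxane/H2O, rt; then NaBH4, MeOH, 0 °C; then K2CO3, MeOH, rt
Reagents that add atoms: osmium tetroxide, O=[Os](=O)(=O)=O; sodium periodate, [Na+].[O-]I(=O)(=O)=O (the new oxygen is delivered by OsO4 and replenished by NaIO4)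
Why: Lemieux–Johnson cleavage should be selective for the monosubstituted terminal alkene because the trisubstituted ring alkene is shielded by the quaternary carbon and the flanking silyl ether and deactivated by two allylic oxygens; borohydride then reduces the aldehyde and methanolic carbonate removes the alkynyl silyl group (protodesilylation).

**Step 10**
Reactants: 18 2-{(1R,4S,5S,6R)-4,5-bis[(tert-butyldimethylsilyl)oxy]-2-[(methoxymethoxy)methyl]-6-methyl-1-(prop-2-yn-1-yl)cyclohex-2-en-1-yl}ethan-1-ol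
Product: 20 2-{(1R,4S,5S,6R)-1-(buta-2,3-dien-1-yl)-4,5-bis[(tert-butyldimethylsilyl)oxy]-2-[(methoxymethoxy)methyl]-6-methylcyclohex-2-en-1-yl}ethan-1-ol, via propargylic amine 19 (not isolated)
Conditions: (CH2O)n, CuBr (30 mol%), iPr2NH, dioxane, reflux
Reagents that add atoms: paraformaldehyde (formaldehyde), C=O
Why: Crabbé homologation: copper-catalysed Mannich coupling of the terminal alkyne with formaldehyde and diisopropylamine gives the propargylic amine, which transfers hydride intramolecularly (retro-ene type) to release the terminal allene and an imine; the free primary alcohol is tolerated.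

**Step 11**
Reactants: 20 2-{(1R,4S,5S,6R)-1-(buta-2,3-dien-1-yl)-4,5-bis[(tert-butyldimethylsilyl)oxy]-2-[(methoxymethoxy)methyl]-6-methylcyclohex-2-en-1-yl}ethan-1-ol
Product: 21 {(1R,4S,5S,6R)-1-(buta-2,3-dien-1-yl)-4,5-bis[(tert-butyldimethylsilyl)oxy]-2-[(methoxymethoxy)methyl]-6-methylcyclohex-2-en-1-yl}acetaldehyde
Conditions: Dess–Martin periodinane, CH2Cl2, 0 °C → rt
Reagents that add atoms: none
Why: Dess–Martin oxidation should convert the primary alcohol into the aldehyde under near-neutral conditions that leave the allene, the acetal and the silyl ethers untouched.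

**Step 12**
Reactants: 21 {(1R,4S,5S,6R)-1-(buta-2,3-dien-1-yl)-4,5-bis[(tert-butyldimethylsilyl)oxy]-2-[(methoxymethoxy)methyl]-6-methylcyclohex-2-en-1-yl}acetaldehyde
Product: 22 (1R,3a'R,4S,5S,6R,6a'R)-4,5-bis[(tert-butyldimethylsilyl)oxy]-2-[(methoxymethoxy)methyl]-6-methyl-3'-methylidenehexahydrospiro[cyclohex-2-ene-1,5'-cyclopenta[b]furan]-2'-one
Conditions: Ru3(CO)12 (2 mol%), CO (20 atm), dioxane, 120 °C
Reagents that add atoms: carbon monoxide, [C-]#[O+]
Why: Hetero-Pauson–Khand (2+2+1) cyclocarbonylation, the known metal-carbonyl reaction of allenyl aldehydes to cis-fused α-methylene-γ-butyrolactones: zerovalent ruthenium binds the aldehyde C=O and the internal C=C of the allene and undergoes oxidative cyclisation to an oxaruthenacyclopentane, CO inserts into the Ru–C(sp2) bond and C–O reductive elimination releases the lactone. The cyclopentane is closed by the C–C bond between the aldehyde carbon and the internal allene CH, a 5-exo closure with respect to both π systems that is helped by the quaternary carbon in the three-atom tether, and the lactone is closed by the acyl C–O reductive elimination. The two new ring-fusion stereocentres should be cis because only the cis-fused bicyclo[3.3.0] metallacycle is attainable. Their configuration relative to the spiro centre depends on the face on which the metallacycle forms: the face syn to the flat sp2 ring carbon should be preferred over the face syn to the sp3 CH(CH3) carbon, whose methyl lies cis to the allenyl arm, and the MOM oxygen may assist by binding the metal on that face. The step also needs reaction at the internal and not the terminal allene π bond, which the three-atom tether secures (five- against six-membered carbocycle), and inertness of the hindered trisubstituted ring alkene.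

**Step 13**
Reactants: 22 (1R,3a'R,4S,5S,6R,6a'R)-4,5-bis[(tert-butyldimethylsilyl)oxy]-2-[(methoxymethoxy)methyl]-6-methyl-3'-methylidenehexahydrospiro[cyclohex-2-ene-1,5'-cyclopenta[b]furan]-2'-one
Product: 24 (1R,3a'R,4S,5S,6R,6a'R)-4,5-bis[(tert-butyldimethylsilyl)oxy]-2-(hydroxymethyl)-6-methyl-3'-methylidenehexahydrospiro[cyclohex-2-ene-1,5'-cyclopenta[b]furan]-2'-one, via bromomethyl ether 23 (not isolated)
Conditions: Me2BBr, CH2Cl2, −78 °C; then sat. NaHCO3, THF
Reagents that add atoms: none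
Why: Dimethylboron bromide should cleave the acetal C–O bond of the MOM ether at −78 °C to the bromomethyl ether, which is hydrolysed on work-up (Lewis-acid acetal cleavage), while the silyl ethers, the lactone and the exocyclic alkene are not affected at this temperature.

**Step 14**
Reactants: 24 (1R,3a'R,4S,5S,6R,6a'R)-4,5-bis[(tert-butyldimethylsilyl)oxy]-2-(hydroxymethyl)-6-methyl-3'-methylidenehexahydrospiro[cyclohex-2-ene-1,5'-cyclopenta[b]furan]-2'-one
Product: 25 [(1R,3a'R,4S,5S,6R,6a'R)-4,5-bis[(tert-butyldimethylsilyl)oxy]-6-methyl-3'-methylidene-2'-oxohexahydrospiro[cyclohex-2-ene-1,5'-cyclopenta[b]furan]-2-yl]methyl (2Z)-2-methylbut-2-enoate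
Conditions: angelic acid, 2,4,6-trichlorobenzoyl chloride, Et3N, toluene, rt; then 24, 70 °C
Reagents that add atoms: angelic acid [(2Z)-2-methylbut-2-enoic acid], C/C=C(/C)C(=O)O
Why: Yamaguchi-type esterification through the mixed 2,4,6-trichlorobenzoic anhydride should acylate the unhindered primary allylic alcohol; leaving out nucleophilic catalysts and strong base limits isomerisation of the (Z)-2-methylbut-2-enoyl group to the (E)-isomer and conjugate addition to the α-methylene lactone.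

**Step 15**
Reactants: 25 [(1R,3a'R,4S,5S,6R,6a'R)-4,5-bis[(tert-butyldimethylsilyl)oxy]-6-methyl-3'-methylidene-2'-oxohexahydrospiro[cyclohex-2-ene-1,5'-cyclopenta[b]furan]-2-yl]methyl (2Z)-2-methylbut-2-enoate
Product: 26 [(1R,3a'R,4S,5S,6R,6a'R)-4,5-dihydroxy-6-methyl-3'-methylidene-2'-oxohexahydrospiro[cyclohex-2-ene-1,5'-cyclopenta[b]furan]-2-yl]methyl (2Z)-2-methylbut-2-enoate
Conditions: HF·pyridine, pyridine, THF, 0 °C → rt
Reagents that add atoms: none
Why: Fluoride-mediated cleavage of both silyl ethers with buffered HF·pyridine (desilylation) should release the trans-diol without touching the angelate, the α-methylene lactone or any stereocentre.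

**Compound list**
1 | (E)-but-2-enal | C/C=C/C=O | starting material
2 | tert-butyl 3-oxobutanoate | CC(=O)CC(=O)OC(C)(C)C | starting material
3 | tert-butyl (3S)-2-acetyl-3-methyl-5-oxopentanoate (epimers at C2) | O=CC[C@H](C)C(C(C)=O)C(=O)OC(C)(C)C | intermediate
4 | tert-butyl (6S)-6-methyl-2-oxocyclohex-3-ene-1-carboxylate (epimers at C1) | O=C1C=CC[C@H](C)C1C(=O)OC(C)(C)C | intermediate
5 | (5S)-5-methylcyclohex-2-en-1-one | O=C1C=CC[C@H](C)C1 | intermediate
6 | lithium (3S)-3-methylcyclohexa-1,5-dien-1-olate | [Li]OC1=C[C@@H](C)CC=C1 | intermediate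
7 | (5S,6R)-5-methyl-6-[3-(trimethylsilyl)prop-2-yn-1-yl]cyclohex-2-en-1-one (trans) | C[Si](C)(C)C#CC[C@H]1C(=O)C=CC[C@@H]1C | intermediate
8 | lithium (3S)-3-methyl-2-[3-(trimethylsilyl)prop-2-yn-1-yl]cyclohexa-1,5-dien-1-olate | [Li]OC1=C(CC#C[Si](C)(C)C)[C@@H](C)CC=C1 | intermediate
9 | (5S,6S)-5-methyl-6-(prop-2-en-1-yl)-6-[3-(trimethylsilyl)prop-2-yn-1-yl]cyclohex-2-en-1-one (allyl trans to methyl) | C=CC[C@@]1(CC#C[Si](C)(C)C)C(=O)C=CC[C@@H]1C | intermediate
10 | (5S,6S)-1-[(methoxymethoxy)methyl]-5-methyl-6-(prop-2-en-1-yl)-6-[3-(trimethylsilyl)prop-2-yn-1-yl]cyclohex-2-en-1-ol (epimers at C1) | C=CC[C@@]1(CC#C[Si](C)(C)C)C(O)(COCOC)C=CC[C@@H]1C | intermediate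
11 | (4S,5S)-3-[(methoxymethoxy)methyl]-5-methyl-4-(prop-2-en-1-yl)-4-[3-(trimethylsilyl)prop-2-yn-1-yl]cyclohex-2-en-1-one | C=CC[C@@]1(CC#C[Si](C)(C)C)C(COCOC)=CC(=O)C[C@@H]1C | intermediate
12 | potassium (3S,4S)-5-[(methoxymethoxy)methyl]-3-methyl-4-(prop-2-en-1-yl)-4-[3-(trimethylsilyl)prop-2-yn-1-yl]cyclohexa-1,5-dien-1-olate | C=CC[C@@]1(CC#C[Si](C)(C)C)C(COCOC)=CC(O[K])=C[C@@H]1C | intermediate
13 | (4S,5R,6S)-6-hydroxy-3-[(methoxymethoxy)methyl]-5-methyl-4-(prop-2-en-1-yl)-4-[3-(trimethylsilyl)prop-2-yn-1-yl]cyclohex-2-en-1-one (OH trans to methyl) | C=CC[C@@]1(CC#C[Si](C)(C)C)C(COCOC)=CC(=O)[C@@H](O)[C@@H]1C | intermediate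
14 | (1S,2S,5S,6R)-4-[(methoxymethoxy)methyl]-6-methyl-5-(prop-2-en-1-yl)-5-[3-(trimethylsilyl)prop-2-yn-1-yl]cyclohex-3-ene-1,2-diol (trans-diol) | C=CC[C@@]1(CC#C[Si](C)(C)C)C(COCOC)=C[C@H](O)[C@@H](O)[C@@H]1C | intermediate
15 | (3S,4S,5R,6S)-3,4-bis[(tert-butyldimethylsilyl)oxy]-1-[(methoxymethoxy)methyl]-5-methyl-6-(prop-2-en-1-yl)-6-[3-(trimethylsilyl)prop-2-yn-1-yl]cyclohex-1-ene | C=CC[C@@]1(CC#C[Si](C)(C)C)C(COCOC)=C[C@H](O[Si](C)(C)C(C)(C)C)[C@@H](O[Si](C)(C)C(C)(C)C)[C@@H]1C | intermediate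
16 | {(1R,4S,5S,6R)-4,5-bis[(tert-butyldimethylsilyl)oxy]-2-[(methoxymethoxy)methyl]-6-methyl-1-[3-(trimethylsilyl)prop-2-yn-1-yl]cyclohex-2-en-1-yl}acetaldehyde | O=CC[C@@]1(CC#C[Si](C)(C)C)C(COCOC)=C[C@H](O[Si](C)(C)C(C)(C)C)[C@@H](O[Si](C)(C)C(C)(C)C)[C@@H]1C | intermediate
17 | 2-{(1R,4S,5S,6R)-4,5-bis[(tert-butyldimethylsilyl)oxy]-2-[(methoxymethoxy)methyl]-6-methyl-1-[3-(trimethylsilyl)prop-2-yn-1-yl]cyclohex-2-en-1-yl}ethan-1-ol | OCC[C@@]1(CC#C[Si](C)(C)C)C(COCOC)=C[C@H](O[Si](C)(C)C(C)(C)C)[C@@H](O[Si](C)(C)C(C)(C)C)[C@@H]1C | intermediate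
18 | 2-{(1R,4S,5S,6R)-4,5-bis[(tert-butyldimethylsilyl)oxy]-2-[(methoxymethoxy)methyl]-6-methyl-1-(prop-2-yn-1-yl)cyclohex-2-en-1-yl}ethan-1-ol | OCC[C@@]1(CC#C)C(COCOC)=C[C@H](O[Si](C)(C)C(C)(C)C)[C@@H](O[Si](C)(C)C(C)(C)C)[C@@H]1C | intermediate
19 | 2-{(1R,4S,5S,6R)-4,5-bis[(tert-butyldimethylsilyl)oxy]-1-[4-(dipropan-2-ylamino)but-2-yn-1-yl]-2-[(methoxymethoxy)methyl]-6-methylcyclohex-2-en-1-yl}ethan-1-ol | OCC[C@@]1(CC#CCN(C(C)C)C(C)C)C(COCOC)=C[C@H](O[Si](C)(C)C(C)(C)C)[C@@H](O[Si](C)(C)C(C)(C)C)[C@@H]1C | intermediate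
20 | 2-{(1R,4S,5S,6R)-1-(buta-2,3-dien-1-yl)-4,5-bis[(tert-butyldimethylsilyl)oxy]-2-[(methoxymethoxy)methyl]-6-methylcyclohex-2-en-1-yl}ethan-1-ol | OCC[C@@]1(CC=C=C)C(COCOC)=C[C@H](O[Si](C)(C)C(C)(C)C)[C@@H](O[Si](C)(C)C(C)(C)C)[C@@H]1C | intermediate
21 | {(1R,4S,5S,6R)-1-(buta-2,3-dien-1-yl)-4,5-bis[(tert-butyldimethylsilyl)oxy]-2-[(methoxymethoxy)methyl]-6-methylcyclohex-2-en-1-yl}acetaldehyde | O=CC[C@@]1(CC=C=C)C(COCOC)=C[C@H](O[Si](C)(C)C(C)(C)C)[C@@H](O[Si](C)(C)C(C)(C)C)[C@@H]1C | intermediate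
22 | (1R,3a'R,4S,5S,6R,6a'R)-4,5-bis[(tert-butyldimethylsilyl)oxy]-2-[(methoxymethoxy)methyl]-6-methyl-3'-methylidenehexahydrospiro[cyclohex-2-ene-1,5'-cyclopenta[b]furan]-2'-one (cis-fused lactone, lactone syn to the alkenyl ring carbon) | C=C1C(=O)O[C@@H]2C[C@@]3(C[C@H]12)C(COCOC)=C[C@H](O[Si](C)(C)C(C)(C)C)[C@@H](O[Si](C)(C)C(C)(C)C)[C@@H]3C | intermediate
23 | (1R,3a'R,4S,5S,6R,6a'R)-2-[(bromomethoxy)methyl]-4,5-bis[(tert-butyldimethylsilyl)oxy]-6-methyl-3'-methylidenehexahydrospiro[cyclohex-2-ene-1,5'-cyclopenta[b]furan]-2'-one | C=C1C(=O)O[C@@H]2C[C@@]3(C[C@H]12)C(COCBr)=C[C@H](O[Si](C)(C)C(C)(C)C)[C@@H](O[Si](C)(C)C(C)(C)C)[C@@H]3C | intermediate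
24 | (1R,3a'R,4S,5S,6R,6a'R)-4,5-bis[(tert-butyldimethylsilyl)oxy]-2-(hydroxymethyl)-6-methyl-3'-methylidenehexahydrospiro[cyclohex-2-ene-1,5'-cyclopenta[b]furan]-2'-one | C=C1C(=O)O[C@@H]2C[C@@]3(C[C@H]12)C(CO)=C[C@H](O[Si](C)(C)C(C)(C)C)[C@@H](O[Si](C)(C)C(C)(C)C)[C@@H]3C | intermediate
25 | [(1R,3a'R,4S,5S,6R,6a'R)-4,5-bis[(tert-butyldimethylsilyl)oxy]-6-methyl-3'-methylidene-2'-oxohexahydrospiro[cyclohex-2-ene-1,5'-cyclopenta[b]furan]-2-yl]methyl (2Z)-2-methylbut-2-enoate | C=C1C(=O)O[C@@H]2C[C@@]3(C[C@H]12)C(COC(=O)/C(C)=C\C)=C[C@H](O[Si](C)(C)C(C)(C)C)[C@@H](O[Si](C)(C)C(C)(C)C)[C@@H]3C | intermediate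
26 | [(1R,3a'R,4S,5S,6R,6a'R)-4,5-dihydroxy-6-methyl-3'-methylidene-2'-oxohexahydrospiro[cyclohex-2-ene-1,5'-cyclopenta[b]furan]-2-yl]methyl (2Z)-2-methylbut-2-enoate | C=C1C(=O)O[C@@H]2C[C@@]3(C[C@H]12)C(COC(=O)/C(C)=C\C)=C[C@H](O)[C@@H](O)[C@@H]3C | target

Total step count: 15. Longest linear sequence: 15 steps (from 1 and 2 to 26).

**Steps most likely to fail**

Step 12. The oxidative cyclisation may show poor facial selectivity with respect to the spiro centre, and the allenyl aldehyde may oligomerise or isomerise at 120 °C before it cyclises. The fallback sets out from 21 and builds the same two rings stepwise at low temperature. Palladium-catalysed silylstannylation of the allene with Me3Si–SnBu3 ([Pd(η3-C3H5)Cl]2, THF, rt) gives an allylstannane that should add at once to the tethered aldehyde through a closed transition state. This gives the cis-2-[1-(trimethylsilyl)ethenyl]cyclopentanol, (2R,3S,5R,8S,9S,10R)-8,9-bis[(tert-butyldimethylsilyl)oxy]-6-[(methoxymethoxy)methyl]-10-methyl-3-[1-(trimethylsilyl)ethenyl]spiro[4.5]dec-6-en-2-ol F1. Iododesilylation with N-iodosuccinimide in MeCN should give the vinyl iodide, (2R,3S,5R,8S,9S,10R)-8,9-bis[(tert-butyldimethylsilyl)oxy]-3-(1-iodoethenyl)-6-[(methoxymethoxy)methyl]-10-methylspiro[4.5]dec-6-en-2-ol F2. Carbonylative lactonisation of F2 (Pd(PPh3)4 as zerovalent palladium, CO 1 atm, Et3N, MeCN, 60 °C) comes back to the route at 22.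

Step 3. C-allylation of the hindered tetrasubstituted enolate may be slow, accompanied by O-allylation, or give insufficient anti-to-methyl selectivity. The fallback sets out from 7. The enolate (LiN(iPr)2, TMEDA, THF, −78 °C) is trapped on oxygen with allyl chloroformate to give the dienyl carbonate, (3S)-3-methyl-2-[3-(trimethylsilyl)prop-2-yn-1-yl]cyclohexa-1,5-dien-1-yl prop-2-en-1-yl carbonate F3. Decarboxylative Tsuji–Trost allylation of F3 follows, with Pd2(dba)3 (zerovalent palladium) and (S)- or (R)-4-tert-butyl-2-[2-(diphenylphosphino)phenyl]-4,5-dihydrooxazole in toluene at rt, using the ligand enantiomer that reinforces attack anti to the methyl group. The allyl group is delivered within the palladium enolate ion pair, and the sequence comes back to the route at 9.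

Step 14. Activation of angelic acid may isomerise the (Z)-alkene to the (E)-isomer, or the acylation may stall. The fallback sets out from 24 and builds the Z-alkene on the substrate. Esterification with 2-[bis(2,2,2-trifluoroethoxy)phosphoryl]propanoic acid (DCC, 4-(dimethylamino)pyridine 5 mol%, CH2Cl2, 0 °C) gives the phosphonate ester, [(1R,3a'R,4S,5S,6R,6a'R)-4,5-bis[(tert-butyldimethylsilyl)oxy]-6-methyl-3'-methylidene-2'-oxohexahydrospiro[cyclohex-2-ene-1,5'-cyclopenta[b]furan]-2-yl]methyl 2-[bis(2,2,2-trifluoroethoxy)phosphoryl]propanoate F4. Still–Gennari olefination of F4 with acetaldehyde (KN(SiMe3)2, 18-crown-6, THF, −78 °C) should give the (Z)-2-methylbut-2-enoate and comes back to the route at 25.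

**Further compounds**
F1 | step 12 | (2R,3S,5R,8S,9S,10R)-8,9-bis[(tert-butyldimethylsilyl)oxy]-6-[(methoxymethoxy)methyl]-10-methyl-3-[1-(trimethylsilyl)ethenyl]spiro[4.5]dec-6-en-2-ol | O[C@@H]1C[C@@]2(C[C@@H]1C(=C)[Si](C)(C)C)C(COCOC)=C[C@H](O[Si](C)(C)C(C)(C)C)[C@@H](O[Si](C)(C)C(C)(C)C)[C@@H]2C
F2 | step 12 | (2R,3S,5R,8S,9S,10R)-8,9-bis[(tert-butyldimethylsilyl)oxy]-3-(1-iodoethenyl)-6-[(methoxymethoxy)methyl]-10-methylspiro[4.5]dec-6-en-2-ol | O[C@@H]1C[C@@]2(C[C@@H]1C(=C)I)C(COCOC)=C[C@H](O[Si](C)(C)C(C)(C)C)[C@@H](O[Si](C)(C)C(C)(C)C)[C@@H]2C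
F3 | step 3 | (3S)-3-methyl-2-[3-(trimethylsilyl)prop-2-yn-1-yl]cyclohexa-1,5-dien-1-yl prop-2-en-1-yl carbonate | C=CCOC(=O)OC1=C(CC#C[Si](C)(C)C)[C@@H](C)CC=C1
F4 | step 14 | [(1R,3a'R,4S,5S,6R,6a'R)-4,5-bis[(tert-butyldimethylsilyl)oxy]-6-methyl-3'-methylidene-2'-oxohexahydrospiro[cyclohex-2-ene-1,5'-cyclopenta[b]furan]-2-yl]methyl 2-[bis(2,2,2-trifluoroethoxy)phosphoryl]propanoate (epimers at the phosphonate carbon) | C=C1C(=O)O[C@@H]2C[C@@]3(C[C@H]12)C(COC(=O)C(C)P(=O)(OCC(F)(F)F)OCC(F)(F)F)=C[C@H](O[Si](C)(C)C(C)(C)C)[C@@H](O[Si](C)(C)C(C)(C)C)[C@@H]3C
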